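**Retrosynthetic overview**

1. The target is a type A bicyclo[3.3.1]nonane acylphloroglucinol of the 7-endo series (C7 prenyl cis to the C2–C4 bridge; at C8 the 4-methylpent-3-enyl group axial in the ring B chair, the methyl equatorial). The last operations are loss of a C3 blocking ester and, before it, exo-face hydroboration/B-alkyl Suzuki coupling of a C7 methylidene (sets C7); the methylidene comes from a C7 ketone and that from a C7 exo-alcohol.
2. Key disconnection (ring B, C1–C8): the C5 side chain of a dearomatized acylphloroglucinol closes onto the acyl-bearing C1 at a tertiary cationoid carbon, as in the biosynthesis. The oxygen of a nerol-derived (2R,3S)-epoxide stands in for the prenyl cation and fixes C8 by inversion through a chair.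
3. C5–C6: alkylative dearomatization of the aromatic prenylated acylphloroglucinol at its prenylated carbon with the epoxy triflate (the counterpart of the second aromatic prenyl transfer).
4. The aromatic piece comes from methyl 2,4,6-trihydroxybenzoate (the ester blocks C3), (R)-2-methylbutanoic acid and prenyl bromide. Ring order: the aromatic ring (later ring A) is there from the start; ring B is closed in step 5.

Assumption: bicyclo[3.3.1]nonane locants (C1 acyl carbon, C3 ester/H carbon, C5 prenylated carbon, C6–C8 new bridge, C9 bridging carbonyl) are used for the ring carbons from the aromatic stage on, and (R)-2-methylbutanoic acid is bought as the single enantiomer.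

**Route**

Step 1
Reactants: 1 (R)-2-methylbutanoic acid; 2 methyl 2,4,6-trihydroxybenzoate
Product: 4 methyl 2,4,6-trihydroxy-3-[(2R)-2-methylbutanoyl]benzoate, via acid chloride 3 (not isolated)
Conditions: (COCl)2, cat. DMF, CH2Cl2, 0 °C to rt; then 2, AlCl3, PhNO2–CH2Cl2, 0 °C to rt
Reagents that add atoms: none
Why: Friedel–Crafts C-acylation of the phloroglucinol ring at one of its two equivalent free positions (the ester that will block C3 is already in place); the acid chloride is made under neutral conditions and the acylation is run at or below room temperature, so the R centre of 1 is carried through without enolization.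

Step 2
Reactants: 4 methyl 2,4,6-trihydroxy-3-[(2R)-2-methylbutanoyl]benzoate; 5 prenyl bromide (1-bromo-3-methylbut-2-ene)
Product: 6 methyl 2,4,6-trihydroxy-3-[(2R)-2-methylbutanoyl]-5-(3-methylbut-2-en-1-yl)benzoate
Conditions: DBU, THF, 0 °C to rt
Reagents that add atoms: none
Why: Base-mediated C-prenylation (C-alkylation of the delocalized phenolate by a soft allylic bromide) at the only remaining ring CH, which becomes C5; no stereocentre is formed and the ring stays aromatic.

Step 3
Reactants: 7 nerol ((2Z)-3,7-dimethylocta-2,6-dien-1-ol)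
Product: 8 [(2R,3S)-3-methyl-3-(4-methylpent-3-en-1-yl)oxiran-2-yl]methanol
Conditions: Ti(OiPr)4 (5 mol %), D-(−)-diethyl tartrate (6 mol %), t-BuOOH, 4 Å MS, CH2Cl2, −20 °C
Reagents that add atoms: tert-butyl hydroperoxide, CC(C)(C)OO
Why: Katsuki–Sharpless asymmetric epoxidation of the allylic alcohol: the Ti(OiPr)4–D-(−)-diethyl tartrate catalyst delivers oxygen to the face that gives the (2R,3S)-cis-epoxide (these carbons become C7 and C8), and the distal alkene, which has no directing hydroxyl, is untouched.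

Step 4
Reactants: 8 [(2R,3S)-3-methyl-3-(4-methylpent-3-en-1-yl)oxiran-2-yl]methanol
Product: 9 [(2R,3S)-3-methyl-3-(4-methylpent-3-en-1-yl)oxiran-2-yl]methyl trifluoromethanesulfonate
Conditions: Tf2O, 2,6-lutidine, CH2Cl2, −78 °C; used at once
Reagents that add atoms: trifluoromethanesulfonic anhydride, O=S(=O)(OS(=O)(=O)C(F)(F)F)C(F)(F)F
Why: O-Sulfonylation of the primary alcohol with a hindered base at −78 °C gives a glycidyl-type triflate reactive enough for C-alkylation at low temperature; no stereocentre is touched.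

Step 5
Reactants: 6 methyl 2,4,6-trihydroxy-3-[(2R)-2-methylbutanoyl]-5-(3-methylbut-2-en-1-yl)benzoate; 9 [(2R,3S)-3-methyl-3-(4-methylpent-3-en-1-yl)oxiran-2-yl]methyl trifluoromethanesulfonate
Product: 13 methyl (1R,5S,7R,8S)-4,7-dihydroxy-8-methyl-1-[(2R)-2-methylbutanoyl]-5-(3-methylbut-2-en-1-yl)-8-(4-methylpent-3-en-1-yl)-2,9-dioxobicyclo[3.3.1]non-3-ene-3-carboxylate, via dearomatized epoxide 10 (not isolated), via bis-silyl dienol ether 11 (not isolated), via bicyclic bis-silyl ether 12 (not isolated)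
Conditions: 6, LiN(SiMe3)2 (3.1 equiv), THF–toluene, −78 °C; add 9, −78 to −40 °C; then dilute with CH2Cl2, 2,6-lutidine, TMSOTf (4 equiv), −78 to −40 °C; then citric acid, MeOH, 0 °C
Reagents that add atoms: none
Why: Proposed new method: a one-flask alkylative dearomatization/epoxide-opening bicyclization in which (a) the lithium phenolate of 6 is C-alkylated by the primary triflate at the prenyl-bearing ring carbon (the acyl- and ester-bearing carbons are deactivated) to give 10 together with about as much of its C5 epimer, because the remote epoxide does not bias the ring face, (b) TMSOTf turns the enolates into the silyl dienol ether 11 and then activates the epoxide, which is opened at its tertiary carbon with inversion by the C1 enol-ether carbon through a chair transition state with C1 anti to the breaking C8–O bond, the silyl group passing from the C2 oxygen to the C7 oxygen to give 12, and (c) acidic methanol removes both silyl groups; only 10 can reach this chair with C1 (its C5 epimer can reach it only with C3 and its products are removed by chromatography, so at most about half of the material is used), which fixes C1 through the bridge, C8 by inversion of the cis-epoxide (the 4-methylpent-3-enyl group cis to C6 ends axial, the methyl equatorial) and leaves the C7 oxygen exo; the closest known reaction types are the alkylative dearomatization of acylphloroglucinols with reactive alkylating agents, cation capture by the acyl-bearing carbon in type A core syntheses, and TMSOTf-promoted epoxide-opening cyclizations of enol ethers at tertiary epoxide carbons.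

Step 6
Reactants: 13 methyl (1R,5S,7R,8S)-4,7-dihydroxy-8-methyl-1-[(2R)-2-methylbutanoyl]-5-(3-methylbut-2-en-1-yl)-8-(4-methylpent-3-en-1-yl)-2,9-dioxobicyclo[3.3.1]non-3-ene-3-carboxylate
Product: 14 methyl (1R,5S,8S)-4-hydroxy-8-methyl-1-[(2R)-2-methylbutanoyl]-5-(3-methylbut-2-en-1-yl)-8-(4-methylpent-3-en-1-yl)-2,7,9-trioxobicyclo[3.3.1]non-3-ene-3-carboxylate
Conditions: Dess–Martin periodinane, CH2Cl2, 0 °C to rt
Reagents that add atoms: none
Why: Dess–Martin oxidation of the secondary C7 alcohol to the ketone (the enolized β-keto ester has no C–H at C3 to over-oxidize and the alkenes are inert); the C7 centre is deliberately erased while C1, C5 and C8 are unchanged.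

Step 7
Reactants: 14 methyl (1R,5S,8S)-4-hydroxy-8-methyl-1-[(2R)-2-methylbutanoyl]-5-(3-methylbut-2-en-1-yl)-8-(4-methylpent-3-en-1-yl)-2,7,9-trioxobicyclo[3.3.1]non-3-ene-3-carboxylate
Product: 15 methyl (1R,5S,8R)-4-hydroxy-8-methyl-7-methylidene-1-[(2R)-2-methylbutanoyl]-5-(3-methylbut-2-en-1-yl)-8-(4-methylpent-3-en-1-yl)-2,9-dioxobicyclo[3.3.1]non-3-ene-3-carboxylate
Conditions: Ph3PCH3Br, KOtBu (3.5 equiv each), THF–toluene, 0 to 50 °C
Reagents that add atoms: methyltriphenylphosphonium bromide, C[P+](c1ccccc1)(c1ccccc1)c1ccccc1.[Br-]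
Why: Wittig methylenation of the only unhindered ketone: C9 and the side-chain ketone are flanked by quaternary carbons and the C2/C4 system reacts first as an acid to give an unreactive enolate (hence the excess ylide); no stereocentre is affected.

Step 8
Reactants: 15 methyl (1R,5S,8R)-4-hydroxy-8-methyl-7-methylidene-1-[(2R)-2-methylbutanoyl]-5-(3-methylbut-2-en-1-yl)-8-(4-methylpent-3-en-1-yl)-2,9-dioxobicyclo[3.3.1]non-3-ene-3-carboxylate; 16 1-bromo-2-methylprop-1-ene
Product: 18 methyl (1R,5S,7S,8R)-4-hydroxy-8-methyl-1-[(2R)-2-methylbutanoyl]-5,7-bis(3-methylbut-2-en-1-yl)-8-(4-methylpent-3-en-1-yl)-2,9-dioxobicyclo[3.3.1]non-3-ene-3-carboxylate, via alkylborane 17 (not isolated)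
Conditions: 9-BBN (3 equiv), THF, 0 °C to rt; then 16, Pd(dppf)Cl2 (5 mol %), K3PO4 (aq), DMF, 50 °C
Reagents that add atoms: none
Why: Hydroboration with 9-BBN picks the 1,1-disubstituted exocyclic alkene over the trisubstituted ones (one equivalent is taken up by the acidic enol) and adds from the exo face because the endo face is screened by ring A, so hydrogen ends exo and the CH2–B group endo (this sets C7 as S); B-alkyl Suzuki–Miyaura coupling with the alkenyl bromide then completes the endo prenyl group.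

Step 9
Reactants: 18 methyl (1R,5S,7S,8R)-4-hydroxy-8-methyl-1-[(2R)-2-methylbutanoyl]-5,7-bis(3-methylbut-2-en-1-yl)-8-(4-methylpent-3-en-1-yl)-2,9-dioxobicyclo[3.3.1]non-3-ene-3-carboxylate
Product: 19 (1S,5S,7S,8R)-4-hydroxy-8-methyl-1-[(2R)-2-methylbutanoyl]-5,7-bis(3-methylbut-2-en-1-yl)-8-(4-methylpent-3-en-1-yl)bicyclo[3.3.1]non-3-ene-2,9-dione
Conditions: LiCl (3 equiv), H2O, DMSO, 110 °C, argon
Reagents that add atoms: none
Why: Krapcho dealkoxycarbonylation (chloride demethylation of the ester, loss of CO2 from the vinylogous β-keto carboxylate, protonation at C3 by water) removes the blocking ester without touching any stereocentre; the C1 descriptor changes from R to S only because the ester no longer counts in the priorities.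

**Compound list**

1 | (R)-2-methylbutanoic acid | CC[C@@H](C)C(=O)O | starting material
2 | methyl 2,4,6-trihydroxybenzoate | COC(=O)c1c(O)cc(O)cc1O | starting material
3 | (R)-2-methylbutanoyl chloride (not isolated) | CC[C@@H](C)C(=O)Cl | intermediate
4 | methyl 2,4,6-trihydroxy-3-[(2R)-2-methylbutanoyl]benzoate | CC[C@@H](C)C(=O)c1c(O)cc(O)c(C(=O)OC)c1O | intermediate
5 | prenyl bromide (1-bromo-3-methylbut-2-ene) | CC(C)=CCBr | starting material
6 | methyl 2,4,6-trihydroxy-3-[(2R)-2-methylbutanoyl]-5-(3-methylbut-2-en-1-yl)benzoate | CC[C@@H](C)C(=O)c1c(O)c(CC=C(C)C)c(O)c(C(=O)OC)c1O | intermediate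
7 | nerol ((2Z)-3,7-dimethylocta-2,6-dien-1-ol) | CC(C)=CCC/C(C)=C\CO | starting material
8 | [(2R,3S)-3-methyl-3-(4-methylpent-3-en-1-yl)oxiran-2-yl]methanol | OC[C@H]1O[C@@]1(C)CCC=C(C)C | intermediate
9 | [(2R,3S)-3-methyl-3-(4-methylpent-3-en-1-yl)oxiran-2-yl]methyl trifluoromethanesulfonate | O=S(=O)(OC[C@H]1O[C@@]1(C)CCC=C(C)C)C(F)(F)F | intermediate
10 | methyl (3S)-2,6-dihydroxy-5-[(2R)-2-methylbutanoyl]-3-(3-methylbut-2-en-1-yl)-3-{[(2R,3S)-3-methyl-3-(4-methylpent-3-en-1-yl)oxiran-2-yl]methyl}-4-oxocyclohexa-1,5-diene-1-carboxylate (dearomatized epoxide; dilithium dienolate in the flask; ring C3 of this name is C5; not isolated) | CC[C@@H](C)C(=O)C1=C(O)C(C(=O)OC)=C(O)[C@](CC=C(C)C)(C[C@H]2O[C@@]2(C)CCC=C(C)C)C1=O | intermediate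
11 | methyl (3S)-5-[(2R)-2-methylbutanoyl]-3-(3-methylbut-2-en-1-yl)-3-{[(2R,3S)-3-methyl-3-(4-methylpent-3-en-1-yl)oxiran-2-yl]methyl}-4-oxo-2,6-bis[(trimethylsilyl)oxy]cyclohexa-1,5-diene-1-carboxylate (bis-silyl dienol ether of 10; not isolated) | CC[C@@H](C)C(=O)C1=C(O[Si](C)(C)C)C(C(=O)OC)=C(O[Si](C)(C)C)[C@](CC=C(C)C)(C[C@H]2O[C@@]2(C)CCC=C(C)C)C1=O | intermediate
12 | methyl (1R,5S,7R,8S)-8-methyl-1-[(2R)-2-methylbutanoyl]-5-(3-methylbut-2-en-1-yl)-8-(4-methylpent-3-en-1-yl)-2,9-dioxo-4,7-bis[(trimethylsilyl)oxy]bicyclo[3.3.1]non-3-ene-3-carboxylate (bicyclic bis-silyl ether; not isolated) | CC[C@@H](C)C(=O)[C@]12C(=O)C(C(=O)OC)=C(O[Si](C)(C)C)[C@](CC=C(C)C)(C[C@@H](O[Si](C)(C)C)[C@@]1(C)CCC=C(C)C)C2=O | intermediate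
13 | methyl (1R,5S,7R,8S)-4,7-dihydroxy-8-methyl-1-[(2R)-2-methylbutanoyl]-5-(3-methylbut-2-en-1-yl)-8-(4-methylpent-3-en-1-yl)-2,9-dioxobicyclo[3.3.1]non-3-ene-3-carboxylate (C7 hydroxyl exo) | CC[C@@H](C)C(=O)[C@]12C(=O)C(C(=O)OC)=C(O)[C@](CC=C(C)C)(C[C@@H](O)[C@@]1(C)CCC=C(C)C)C2=O | intermediate
14 | methyl (1R,5S,8S)-4-hydroxy-8-methyl-1-[(2R)-2-methylbutanoyl]-5-(3-methylbut-2-en-1-yl)-8-(4-methylpent-3-en-1-yl)-2,7,9-trioxobicyclo[3.3.1]non-3-ene-3-carboxylate | CC[C@@H](C)C(=O)[C@]12C(=O)C(C(=O)OC)=C(O)[C@](CC=C(C)C)(CC(=O)[C@@]1(C)CCC=C(C)C)C2=O | intermediate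
15 | methyl (1R,5S,8R)-4-hydroxy-8-methyl-7-methylidene-1-[(2R)-2-methylbutanoyl]-5-(3-methylbut-2-en-1-yl)-8-(4-methylpent-3-en-1-yl)-2,9-dioxobicyclo[3.3.1]non-3-ene-3-carboxylate (C8 geometry unchanged; descriptor changes with priorities) | CC[C@@H](C)C(=O)[C@]12C(=O)C(C(=O)OC)=C(O)[C@](CC=C(C)C)(CC(=C)[C@@]1(C)CCC=C(C)C)C2=O | intermediate
16 | 1-bromo-2-methylprop-1-ene | CC(C)=CBr | starting material
17 | methyl (1R,5S,7S,8R)-7-[(9-borabicyclo[3.3.1]nonan-9-yl)methyl]-4-hydroxy-8-methyl-1-[(2R)-2-methylbutanoyl]-5-(3-methylbut-2-en-1-yl)-8-(4-methylpent-3-en-1-yl)-2,9-dioxobicyclo[3.3.1]non-3-ene-3-carboxylate (not isolated) | CC[C@@H](C)C(=O)[C@]12C(=O)C(C(=O)OC)=C(O)[C@](CC=C(C)C)(C[C@H](CB3C4CCCC3CCC4)[C@@]1(C)CCC=C(C)C)C2=O | intermediate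
18 | methyl (1R,5S,7S,8R)-4-hydroxy-8-methyl-1-[(2R)-2-methylbutanoyl]-5,7-bis(3-methylbut-2-en-1-yl)-8-(4-methylpent-3-en-1-yl)-2,9-dioxobicyclo[3.3.1]non-3-ene-3-carboxylate | CC[C@@H](C)C(=O)[C@]12C(=O)C(C(=O)OC)=C(O)[C@](CC=C(C)C)(C[C@H](CC=C(C)C)[C@@]1(C)CCC=C(C)C)C2=O | intermediate
19 | (1S,5S,7S,8R)-4-hydroxy-8-methyl-1-[(2R)-2-methylbutanoyl]-5,7-bis(3-methylbut-2-en-1-yl)-8-(4-methylpent-3-en-1-yl)bicyclo[3.3.1]non-3-ene-2,9-dione | CC[C@@H](C)C(=O)[C@]12C(=O)C=C(O)[C@](CC=C(C)C)(C[C@H](CC=C(C)C)[C@@]1(C)CCC=C(C)C)C2=O | target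

**Count and risks**

Total step count: 9. Longest linear sequence: 7 steps (1, 2, 5, 6, 7, 8, 9; the branch 3, 4 joins at step 5).

Most likely to fail, first: step 5. The triflate may alkylate oxygen instead of C5, and a lithium enolate oxygen may open the epoxide at C7 before silylation. Oxygen or C3 may also capture the C8 cationoid centre instead of the acyl-bearing C1, and TMSOTf can attack THF if the mixture is not diluted and kept cold. Even when all goes well, only the half of the material that is 10 can give 13. Fallback, setting out from 6 (with 9) and coming back at 13: the two events are separated and the oxygen nucleophiles are capped. The alkylation alone is run and quenched cold so that 10 is isolated and separated from its C5 epimer; TMSCHN2 in MeOH–toluene converts it into the C2,C4-bis(O-methyl) ether of 10 F1. TMSOTf and 2,6-lutidine in CH2Cl2 at −78 °C then bring about an enol ether–epoxide cyclization at C1, the C2 methyl being passed to lutidine, which gives the C7 trimethylsilyl ether C4 methyl ether of 13 F2. Citric acid in MeOH removes the silyl group to give the C4 O-methyl ether of 13 F3, and dilute aqueous LiOH in THF cleaves this vinylogous methyl ester and returns 13.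

Second: step 8. The organoborane must form next to a quaternary carbon in the presence of two hindered ketones and an acidic enol, and the B-alkyl coupling may stall. Fallback, setting out from 15 and coming back at 18: the boron is removed and the bond is made by cross-electrophile coupling of an isolated alkyl iodide, which needs no basic organometallic and tolerates the acidic enol. Hydroboration with 9-BBN (through 17, same exo-face hydrogen delivery) followed by NaBO3 oxidation gives the endo C7 hydroxymethyl compound F4. I2, PPh3 and imidazole give the endo C7 iodomethyl compound F5. NiI2 with 4,4′-di-tert-butyl-2,2′-bipyridine, Mn powder and NaI in DMPU then couples F5 with 16 reductively to give 18. This fallback answers the coupling half of the risk; it still relies on the hydroboration.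

Third: step 7. The ylide may only enolize the C7 ketone, which sits next to the quaternary C8, or the base may erode the side-chain centre. Fallback, setting out from 14 and coming back at 15: a Peterson olefination in two stages. Me3SiCH2Li with CeCl3 in THF at −78 °C (one extra equivalent for the enol) adds to the C7 carbonyl from the exo face without enolizing it, giving the C7 β-hydroxysilane F6; KH in THF then eliminates the silanolate to give 15.

Further compounds
F1 | step 5 | C2,C4-bis(O-methyl) ether of 10: methyl (3S)-2,6-dimethoxy-5-[(2R)-2-methylbutanoyl]-3-(3-methylbut-2-en-1-yl)-3-{[(2R,3S)-3-methyl-3-(4-methylpent-3-en-1-yl)oxiran-2-yl]methyl}-4-oxocyclohexa-1,5-diene-1-carboxylate | CC[C@@H](C)C(=O)C1=C(OC)C(C(=O)OC)=C(OC)[C@](CC=C(C)C)(C[C@H]2O[C@@]2(C)CCC=C(C)C)C1=O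
F2 | step 5 | C7 trimethylsilyl ether C4 methyl ether of 13: methyl (1R,5S,7R,8S)-4-methoxy-8-methyl-1-[(2R)-2-methylbutanoyl]-5-(3-methylbut-2-en-1-yl)-8-(4-methylpent-3-en-1-yl)-2,9-dioxo-7-[(trimethylsilyl)oxy]bicyclo[3.3.1]non-3-ene-3-carboxylate | CC[C@@H](C)C(=O)[C@]12C(=O)C(C(=O)OC)=C(OC)[C@](CC=C(C)C)(C[C@@H](O[Si](C)(C)C)[C@@]1(C)CCC=C(C)C)C2=O
F3 | step 5 | C4 O-methyl ether of 13: methyl (1R,5S,7R,8S)-7-hydroxy-4-methoxy-8-methyl-1-[(2R)-2-methylbutanoyl]-5-(3-methylbut-2-en-1-yl)-8-(4-methylpent-3-en-1-yl)-2,9-dioxobicyclo[3.3.1]non-3-ene-3-carboxylate | CC[C@@H](C)C(=O)[C@]12C(=O)C(C(=O)OC)=C(OC)[C@](CC=C(C)C)(C[C@@H](O)[C@@]1(C)CCC=C(C)C)C2=O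
F4 | step 8 | endo C7 hydroxymethyl compound: methyl (1R,5S,7S,8R)-4-hydroxy-7-(hydroxymethyl)-8-methyl-1-[(2R)-2-methylbutanoyl]-5-(3-methylbut-2-en-1-yl)-8-(4-methylpent-3-en-1-yl)-2,9-dioxobicyclo[3.3.1]non-3-ene-3-carboxylate | CC[C@@H](C)C(=O)[C@]12C(=O)C(C(=O)OC)=C(O)[C@](CC=C(C)C)(C[C@H](CO)[C@@]1(C)CCC=C(C)C)C2=O
F5 | step 8 | endo C7 iodomethyl compound: methyl (1R,5S,7S,8R)-4-hydroxy-7-(iodomethyl)-8-methyl-1-[(2R)-2-methylbutanoyl]-5-(3-methylbut-2-en-1-yl)-8-(4-methylpent-3-en-1-yl)-2,9-dioxobicyclo[3.3.1]non-3-ene-3-carboxylate | CC[C@@H](C)C(=O)[C@]12C(=O)C(C(=O)OC)=C(O)[C@](CC=C(C)C)(C[C@H](CI)[C@@]1(C)CCC=C(C)C)C2=O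
F6 | step 7 | C7 β-hydroxysilane: methyl (1R,5S,7S,8S)-4,7-dihydroxy-8-methyl-1-[(2R)-2-methylbutanoyl]-5-(3-methylbut-2-en-1-yl)-8-(4-methylpent-3-en-1-yl)-2,9-dioxo-7-[(trimethylsilyl)methyl]bicyclo[3.3.1]non-3-ene-3-carboxylate | CC[C@@H](C)C(=O)[C@]12C(=O)C(C(=O)OC)=C(O)[C@](CC=C(C)C)(C[C@@](O)(C[Si](C)(C)C)[C@@]1(C)CCC=C(C)C)C2=O
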